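The runs were computed with constants of no real substance; the scatter is artificial.

Target in Thursday's run stays at or below 10% while electrophile falls to 72%, so I follow the electrophile.

| flask | electrophile | nucleophile | protic impurity | remark | time |
|---|---|---|---|---|---|
| Thursday's | 0.10 M (fed, over 2.0 min) | 0.78 equiv | 0.020 M | run made earlier; the fed solution adds 0.50 times the starting volume |  |
| red | 0.10 M (fed, over 2.0 min) | 1.00 equiv | 0.0200 M | the fed solution adds 0.50 times the starting volume | 25 min |
| teal | 0.10 M (fed, over 2.0 min) | 1.50 equiv | 0.0200 M | the fed solution adds 0.50 times the starting volume | 25 min |

Thursday's run (percent of the electrophile charged)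

| time / min | electrophile / % | target / % |
|---|---|---|
| 4.00 | 95 | 2 |
| 8.00 | 91 | 7 |
| 10.0 | 85 | 8 |
| 15.0 | 80 | 5 |
| 20.0 | 76 | 10 |
| 25.0 | 72 | 7 |

(standard deviation of a reading: 1.5 percentage points)

- every charge counts on the volume at the start, and the solution that is fed holds the whole dose

- part of the electrophile that has reacted at the end, red
- part of the electrophile that has reacted at the end, teal
- what raising the equivalents of nucleophile from its lowest to its highest value here does to the part of the electrophile that has reacted (changes below 5 percentage points count as none) (no change / it rises / it falls)

I take the protic impurity to remove nucleophile at once, one for one, which leaves Thursday's flask 0.0580 M of free nucleophile, n. I take n to fall one for one with electrophile after that, so Thursday's n averages 0.0365 M between 10.0 min and 25.0 min. Over that stretch Thursday's electrophile goes from 85% to 72%, which reads as a lifetime τ of 90.4 min. I carry the product P = τ·n, read as 3.30 M·min, the lifetime product; P/n is then the pseudo-first-order lifetime of electrophile at a given n.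

By my count red starts with n = 0.0800 M, so τ = 41.2 min. By the same count teal starts with n = 0.130 M, so τ = 25.4 min. Integrating the second-order loss from mid-feed over 24.0 min, I get 35.1% reacted for red and 51.4% for teal, a rise of 16 percentage points.

The forecast, assuming that “the impurity destroys nucleophile quickly”, says 36% and 53%, slightly above my figures, and it rises.

The flasks give 39.3% for red and 56.3% for teal: it rises, by 17 points.

    electrophile + nucleophile → acid set free + target (k = 0.00650 M⁻¹ s⁻¹)
    nucleophile + acid set free ⇌ protonated nucleophile, settled at all times (K = 36000 M⁻¹)
    nucleophile + protic impurity → quenched reagent (k = 0.850 M⁻¹ s⁻¹)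
    electrophile + target → side product (k = 0.0220 M⁻¹ s⁻¹)

In teal, electrophile use through nucleophile runs 2.0 times its use through target at 8.20 min, but 0.92 times at 25.0 min. Teal ends with 38.4% as side product against 17.9% as target. Teal's starting lifetime P/n of 25.4 min is close to its 25 min run, and teal ends with 43.7% electrophile. A neighbour flask is teal at 0.040 M electrophile, with equivalents and loadings held; by my count it starts with n = 0.0400 M, equal to its electrophile, so P gives τ = 82.5 min and 77.5% left; that flask holds 76.5% electrophile.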